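**Plan**
- The retrosynthesis first cuts the C3–OH bond (back to C3–Br), then both ring bonds to C3 (C2–C3 and C3–C4), so that C3 leaves as the carbon of dibromocarbene.
- The enabling feature: in ring C, C3 sits between C2 (bonded to O1 and the 4-methoxyphenyl ring) and the C4 carbonyl. Without C3 these two atoms are the C2=C3 enol-ether bond of a 2-aryl-3-silyloxybenzofuran.
- The benzofuranone is cut at O1–C2 (phenoxide displacing an α-bromide) and at C3–C3a (acylation of 2,3,4,5-tetramethoxyphenol with 4-methoxyphenylacetic acid).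
- Forward: ring A is taken fully oxygenated, acylated, closed to the five-membered furanone and silylated. The furan is then expanded to the six-membered pyranone by one-carbon insertion, and the bromine left on C3 is exchanged for hydroxyl.
- Stereochemistry: the target has no stereocentre; the stereocentres of 7, 8 and 11 are racemic and are erased on the way.

Key step: step 7

Remark: compounds 1, 5 and 10 are taken as purchased; no stereocontrol is needed anywhere.

Step 1
Reactants: 1 1,2,3,4-tetramethoxybenzene
Product: 2 2,3,4,5-tetramethoxybenzaldehyde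
Conditions: POCl3, DMF, 0 °C to 80 °C; then H2O, 0 °C to rt
Reagents that add atoms: dimethylformamide (CN(C)C=O); water (O)
Why: Vilsmeier–Haack formylation of an electron-rich arene whose two free positions are equivalent, so only one aldehyde can form.

Step 2
Reactants: 2 2,3,4,5-tetramethoxybenzaldehyde
Product: 4 2,3,4,5-tetramethoxyphenol, via aryl formate 3 (not isolated)
Conditions: mCPBA, CH2Cl2, 0 °C to rt; NaHCO3 wash; then cat. K2CO3, MeOH, rt, argon
Reagents that add atoms: 3-chloroperbenzoic acid (OOC(=O)c1cccc(Cl)c1)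
Why: Baeyer–Villiger (Dakin-type) oxidation in which the electron-rich aryl group migrates, followed by methanolysis of the formate to free the phenol.

Step 3
Reactants: 4 2,3,4,5-tetramethoxyphenol; 5 4-methoxyphenylacetic acid
Product: 6 1-(2-hydroxy-3,4,5,6-tetramethoxyphenyl)-2-(4-methoxyphenyl)ethan-1-one
Conditions: BF3·OEt2 (neat), 85 °C; then H2O/MeOH, 60 °C
Reagents that add atoms: none
Why: BF3-promoted Friedel–Crafts acylation of a phenol (through the aryl ester and a Fries-type ortho shift), the standard entry to 2-hydroxydeoxybenzoins; the only unsubstituted ring carbon lies ortho to the hydroxyl.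

Step 4
Reactants: 6 1-(2-hydroxy-3,4,5,6-tetramethoxyphenyl)-2-(4-methoxyphenyl)ethan-1-one
Product: 7 2-bromo-1-(2-hydroxy-3,4,5,6-tetramethoxyphenyl)-2-(4-methoxyphenyl)ethan-1-one (racemic)
Conditions: CuBr2 (2 equiv), EtOAc/CHCl3, reflux
Reagents that add atoms: copper dibromide CuBr2 (Br[Cu]Br)
Why: α-Bromination of a readily enolised benzylic ketone with CuBr2, a heterogeneous halogenation that brominates hydroxyaryl ketones at the α-carbon and spares the ring; ring A has no free position.

Step 5
Reactants: 7 2-bromo-1-(2-hydroxy-3,4,5,6-tetramethoxyphenyl)-2-(4-methoxyphenyl)ethan-1-one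
Product: 8 4,5,6,7-tetramethoxy-2-(4-methoxyphenyl)-1-benzofuran-3(2H)-one (racemic)
Conditions: K2CO3, degassed acetone, rt, argon
Reagents that add atoms: none
Why: Intramolecular Williamson etherification (5-exo-tet) of the phenoxide onto the activated α-bromoketone, the usual closure of α-halo-2-hydroxyaryl ketones to benzofuran-3(2H)-ones; air is excluded to suppress autoxidation at C2.

Step 6
Reactants: 8 4,5,6,7-tetramethoxy-2-(4-methoxyphenyl)-1-benzofuran-3(2H)-one
Product: 9 tert-butyl(dimethyl){[4,5,6,7-tetramethoxy-2-(4-methoxyphenyl)-1-benzofuran-3-yl]oxy}silane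
Conditions: TBSOTf, Et3N, CH2Cl2, 0 °C, argon
Reagents that add atoms: tert-butyldimethylsilyl trifluoromethanesulfonate (CC(C)(C)[Si](C)(C)OS(=O)(=O)C(F)(F)F)
Why: Silyl enol ether formation by soft enolisation; O-silylation of the acidic C2–H ketone is driven by aromatisation to the benzofuran.

Step 7
Reactants: 9 tert-butyl(dimethyl){[4,5,6,7-tetramethoxy-2-(4-methoxyphenyl)-1-benzofuran-3-yl]oxy}silane; 10 bromoform
Product: 12 3-bromo-5,6,7,8-tetramethoxy-2-(4-methoxyphenyl)-4H-chromen-4-one, via dibromocyclopropane adduct 11 (not isolated)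
Conditions: CHBr3, KOtBu, hexane/toluene, −20 °C to rt, argon; then H2O
Reagents that add atoms: none
Why: Proposed new method: dibromocarbene, formed by α-elimination from bromoform with KOtBu, should add in a concerted [2+1] manner to the C2=C3 enol-ether bond of 9 to give the 1,1-dibromocyclopropa[b]benzofuran 11; departure of the bromide lying over the five-membered ring, pushed by the lone pairs of O1 and the silyloxy oxygen, triggers disrotatory two-electron electrocyclic opening of the former C2–C3 bond, and transfer of the silyl group from the silyloxy-allyl cation to bromide leaves the C4 carbonyl and the C2=C3(Br) bond of 12. The closest known reactions are the dihalocarbene ring expansion of cyclic silyl enol ethers to 2-halo-2-enones and the Ciamician–Dennstedt-type one-carbon expansion of indoles and benzofurans with halocarbenes. The six-membered pyranone (ring C) does not arise by end-to-end cyclisation but by cheletropic closure of the three-membered ring followed by its electrocyclic opening, which places the new carbon between the old C2 and C3 of the furan. No stereocentre remains, because the two stereocentres of racemic 11 become trigonal. The step needs attack at the furan double bond only: ring A has no free position, the anisyl ring is far less nucleophilic than a doubly oxygen-substituted enol ether, and the tert-butyldimethylsilyl group should resist tert-butoxide at low temperature so that the neutral enol ether, not the enolate, meets the carbene.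

Step 8
Reactants: 12 3-bromo-5,6,7,8-tetramethoxy-2-(4-methoxyphenyl)-4H-chromen-4-one
Product: 14 3-hydroxy-5,6,7,8-tetramethoxy-2-(4-methoxyphenyl)-4H-chromen-4-one, via pinacol boronate 13 (not isolated)
Conditions: B2pin2, cat. PdCl2(dppf), KOAc, 1,4-dioxane, 85 °C; then NaBO3·4H2O, THF/H2O, rt
Reagents that add atoms: bis(pinacolato)diboron (CC1(C)OB(OC1(C)C)B1OC(C)(C)C(C)(C)O1); sodium perborate NaBO3·4H2O ([Na+].[Na+].O[B-]1(O)OO[B-](O)(O)OO1)
Why: Miyaura borylation of the alkenyl bromide followed by perborate oxidation of the carbon–boron bond under weakly basic conditions that the pyranone tolerates; the enol formed is the stable flavonol tautomer.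

**Compound list**
1 | 1,2,3,4-tetramethoxybenzene | COc1ccc(OC)c(OC)c1OC | starting material
2 | 2,3,4,5-tetramethoxybenzaldehyde | COc1cc(C=O)c(OC)c(OC)c1OC | intermediate
3 | 2,3,4,5-tetramethoxyphenyl formate (formed in the flask, not isolated) | COc1cc(OC=O)c(OC)c(OC)c1OC | intermediate
4 | 2,3,4,5-tetramethoxyphenol | COc1cc(O)c(OC)c(OC)c1OC | intermediate
5 | 4-methoxyphenylacetic acid | COc1ccc(CC(=O)O)cc1 | starting material
6 | 1-(2-hydroxy-3,4,5,6-tetramethoxyphenyl)-2-(4-methoxyphenyl)ethan-1-one | COc1ccc(CC(=O)c2c(O)c(OC)c(OC)c(OC)c2OC)cc1 | intermediate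
7 | 2-bromo-1-(2-hydroxy-3,4,5,6-tetramethoxyphenyl)-2-(4-methoxyphenyl)ethan-1-one (racemic) | COc1ccc(C(Br)C(=O)c2c(O)c(OC)c(OC)c(OC)c2OC)cc1 | intermediate
8 | 4,5,6,7-tetramethoxy-2-(4-methoxyphenyl)-1-benzofuran-3(2H)-one (racemic) | COc1ccc(C2Oc3c(OC)c(OC)c(OC)c(OC)c3C2=O)cc1 | intermediate
9 | tert-butyl(dimethyl){[4,5,6,7-tetramethoxy-2-(4-methoxyphenyl)-1-benzofuran-3-yl]oxy}silane | COc1ccc(-c2oc3c(OC)c(OC)c(OC)c(OC)c3c2O[Si](C)(C)C(C)(C)C)cc1 | intermediate
10 | bromoform | BrC(Br)Br | starting material
11 | 1,1-dibromo-6b-[(tert-butyldimethylsilyl)oxy]-3,4,5,6-tetramethoxy-1a-(4-methoxyphenyl)-1a,6b-dihydro-1H-cyclopropa[b][1]benzofuran (racemic, cis-fused; formed in the flask, not isolated) | COc1ccc(cc1)C12Oc3c(OC)c(OC)c(OC)c(OC)c3C1(O[Si](C)(C)C(C)(C)C)C2(Br)Br | intermediate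
12 | 3-bromo-5,6,7,8-tetramethoxy-2-(4-methoxyphenyl)-4H-chromen-4-one | COc1ccc(-c2oc3c(OC)c(OC)c(OC)c(OC)c3c(=O)c2Br)cc1 | intermediate
13 | 5,6,7,8-tetramethoxy-2-(4-methoxyphenyl)-3-(4,4,5,5-tetramethyl-1,3,2-dioxaborolan-2-yl)-4H-chromen-4-one (formed in the flask, not isolated) | COc1ccc(-c2oc3c(OC)c(OC)c(OC)c(OC)c3c(=O)c2B4OC(C)(C)C(C)(C)O4)cc1 | intermediate
14 | 3-hydroxy-5,6,7,8-tetramethoxy-2-(4-methoxyphenyl)-4H-chromen-4-one | COc1ccc(-c2oc3c(OC)c(OC)c(OC)c(OC)c3c(=O)c2O)cc1 | target

**Total step count:** 8
**Longest linear sequence:** 8 steps (1 to 14)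

**Steps most likely to fail**

Step 7. The carbene may fail to add to the hindered, tetrasubstituted enol-ether bond, or tert-butoxide may strip the silyl group so that the resulting enolate is only C-alkylated at C2. Ring C would then be built by established flavone chemistry, setting out from phenol 4. C-Acetylation of 4 with acetic acid in BF3·OEt2 should give 1-(2-hydroxy-3,4,5,6-tetramethoxyphenyl)ethan-1-one F1. O-Acylation with 4-methoxybenzoyl chloride in pyridine should give 2-acetyl-3,4,5,6-tetramethoxyphenyl 4-methoxybenzoate F2. Baker–Venkataraman rearrangement (KOH, pyridine, 50 °C) should give 1-(2-hydroxy-3,4,5,6-tetramethoxyphenyl)-3-(4-methoxyphenyl)propane-1,3-dione F3. Bromination of the central methylene with CuBr2 should give 2-bromo-1-(2-hydroxy-3,4,5,6-tetramethoxyphenyl)-3-(4-methoxyphenyl)propane-1,3-dione F4. Acid-mediated cyclodehydration (H2SO4, AcOH) then closes ring C, and the route is rejoined at 12.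

Step 8. Borylation may be overtaken by protodebromination, or the C3 boronate may lose boron by protonation before it is oxidised. The hydroxyl would then be introduced by oxidation of the C3–H flavone, setting out from 12. Hydrogenolysis (H2, Pd/C, Et3N, EtOAc) should give 5,6,7,8-tetramethoxy-2-(4-methoxyphenyl)-4H-chromen-4-one F5, which is tangeretin. Dimethyldioxirane in acetone/CH2Cl2 should epoxidise the C2=C3 bond to 3,4,5,6-tetramethoxy-1a-(4-methoxyphenyl)-1a,7a-dihydro-7H-oxireno[2,3-b]chromen-7-one F6. With catalytic p-TsOH this epoxide should isomerise to the flavonol, rejoining the route at 14.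

Step 4. Bromination may continue at C2 after premature ring closure, may attack the anisyl ring, or ring A may suffer oxidative demethylation. The order of bond formation at the furanone would then be reversed (O1–C2 first, C3–C3a second), setting out from 4. Methyl 4-methoxyphenylacetate is brominated (NBS, AIBN, PhCF3, reflux) to methyl 2-bromo-2-(4-methoxyphenyl)acetate F7. Phenol 4 is O-alkylated with it (K2CO3, acetone) to methyl 2-(4-methoxyphenyl)-2-(2,3,4,5-tetramethoxyphenoxy)acetate F8. Saponification (LiOH, THF/H2O) gives 2-(4-methoxyphenyl)-2-(2,3,4,5-tetramethoxyphenoxy)acetic acid F9. Intramolecular Friedel–Crafts acylation at the single free ring position (trifluoroacetic anhydride, CH2Cl2, or P2O5 in MeSO3H) then gives the benzofuranone, rejoining the route at 8.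

**Further compounds**
F1 | step 7 | 1-(2-hydroxy-3,4,5,6-tetramethoxyphenyl)ethan-1-one | CC(=O)c1c(O)c(OC)c(OC)c(OC)c1OC
F2 | step 7 | 2-acetyl-3,4,5,6-tetramethoxyphenyl 4-methoxybenzoate | COc1ccc(cc1)C(=O)Oc1c(OC)c(OC)c(OC)c(OC)c1C(C)=O
F3 | step 7 | 1-(2-hydroxy-3,4,5,6-tetramethoxyphenyl)-3-(4-methoxyphenyl)propane-1,3-dione | COc1ccc(cc1)C(=O)CC(=O)c1c(O)c(OC)c(OC)c(OC)c1OC
F4 | step 7 | 2-bromo-1-(2-hydroxy-3,4,5,6-tetramethoxyphenyl)-3-(4-methoxyphenyl)propane-1,3-dione (racemic) | COc1ccc(cc1)C(=O)C(Br)C(=O)c1c(O)c(OC)c(OC)c(OC)c1OC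
F5 | step 8 | 5,6,7,8-tetramethoxy-2-(4-methoxyphenyl)-4H-chromen-4-one (tangeretin) | COc1ccc(-c2cc(=O)c3c(OC)c(OC)c(OC)c(OC)c3o2)cc1
F6 | step 8 | 3,4,5,6-tetramethoxy-1a-(4-methoxyphenyl)-1a,7a-dihydro-7H-oxireno[2,3-b]chromen-7-one (racemic) | COc1ccc(cc1)C12OC1C(=O)c1c(OC)c(OC)c(OC)c(OC)c1O2
F7 | step 4 | methyl 2-bromo-2-(4-methoxyphenyl)acetate (racemic) | COC(=O)C(Br)c1ccc(OC)cc1
F8 | step 4 | methyl 2-(4-methoxyphenyl)-2-(2,3,4,5-tetramethoxyphenoxy)acetate (racemic) | COC(=O)C(Oc1cc(OC)c(OC)c(OC)c1OC)c1ccc(OC)cc1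
F9 | step 4 | 2-(4-methoxyphenyl)-2-(2,3,4,5-tetramethoxyphenoxy)acetic acid (racemic) | OC(=O)C(Oc1cc(OC)c(OC)c(OC)c1OC)c1ccc(OC)cc1
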